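**Retrosynthetic overview**
1. Crotobarin ⇐ C16 α-methylenation and O-acetylation of a 14-hydroxy-15-oxo-bicyclo[2.2.2]octane δ-lactone.
2. Bicyclo[2.2.2]octane ⇐ one-pot diazo formation / formyl homologation (C8–C15) / aldol (C8–C14) of a C8 sulfonylhydrazone whose C9 carries a symmetric two-aldehyde arm (arm selection sets C12).
3. C8 ketone + C9 δ-lactone ⇐ α-ketol 1,2-shift of the C11 side chain from C8 to C9 in an α-hydroxy ketone, pulled by lactonisation (key skeletal step, sets C9).
4. α-Hydroxy ketone ⇐ 2-methylcyclohex-2-enone by α′-alkylation (C8–C11), Cu-catalysed isopropenyl addition (C5), enolate Michael addition to methyl acrylate (C10), enolate hydroxylation (C8–O).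
5. Ring order: ring B (bought) → δ-lactone → ring C′ (C8, C9, C11, C12, C16, C15) → bicyclo[2.2.2]octane.

Assumption: 4-(bromomethyl)cyclopent-1-ene (compound 1) is taken as a catalogue building block.
Atom labels C1–C20 are those of the target: C1–C3 lactone chain, C4 isopropenyl carbon, C5–C10 ring B, C20 methyl on C10, C11–C16 bridge carbons, C17 exo-methylene.

**Route**

Step 1
Reactants: 1 4-(bromomethyl)cyclopent-1-ene
Product: 3 3-(bromomethyl)-1,1,5,5-tetramethoxypentane, via dialdehyde 2 (not isolated)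
Conditions: O3, CH2Cl2/MeOH (4:1), −78 °C; Me2S, −78 °C → rt; then HC(OMe)3, p-TsOH (cat.), rt
Reagents that add atoms: ozone [O-][O+]=O (oxygens of 2); trimethyl orthoformate COC(OC)OC (methoxy groups of 3)
Why: Ozonolysis of the symmetric cyclopentene with reductive work-up, then acid-catalysed acetalisation, gives the achiral two-arm bis-acetal in which the future C12 is still prochiral; no stereocentre is formed.

Step 2
Reactants: 4 2-methylcyclohex-2-en-1-one; 3 3-(bromomethyl)-1,1,5,5-tetramethoxypentane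
Product: 6 rac-6-[4,4-dimethoxy-2-(2,2-dimethoxyethyl)butyl]-2-methylcyclohex-2-en-1-one, via lithium dienolate 5 (not isolated)
Conditions: LiN(i-Pr)2, THF, −78 °C; then 3, DMPU, −78 → 0 °C
Reagents that add atoms: none
Why: Kinetic α′-deprotonation gives the cross-conjugated lithium dienolate, which is C-alkylated by the primary bromide (SN2 enolate alkylation); the new C8 centre is racemic and is erased in step 5.

Step 3
Reactants: 6 rac-6-[4,4-dimethoxy-2-(2,2-dimethoxyethyl)butyl]-2-methylcyclohex-2-en-1-one; 7 isopropenylmagnesium bromide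
Product: 9 trimethyl({(3S)-6-[4,4-dimethoxy-2-(2,2-dimethoxyethyl)butyl]-2-methyl-3-(prop-1-en-2-yl)cyclohex-1-en-1-yl}oxy)silane (both C6 epimers), via magnesium enolate 8 (not isolated)
Conditions: 7 (1.5 equiv), CuBr·SMe2 (5 mol %), the appropriate enantiomer of 1-[2-(diphenylphosphanyl)ferrocenyl]ethyl(dicyclohexyl)phosphane (Josiphos, 6 mol %), t-BuOMe, −78 °C; then Me3SiCl, Et3N, DMPU, −78 → 0 °C
Reagents that add atoms: chlorotrimethylsilane C[Si](C)(C)Cl
Why: Copper-catalysed asymmetric conjugate addition of a Grignard reagent sets C5 (S) under ligand control (whichever antipode of the diphosphine delivers this configuration is used), overriding the remote racemic C8 centre; silylation keeps the enolate regiodefined.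

Step 4
Reactants: 9 trimethyl({(3S)-6-[4,4-dimethoxy-2-(2,2-dimethoxyethyl)butyl]-2-methyl-3-(prop-1-en-2-yl)cyclohex-1-en-1-yl}oxy)silane; 10 methyl acrylate
Product: 12 methyl 3-[(1S,6S)-3-[4,4-dimethoxy-2-(2,2-dimethoxyethyl)butyl]-1-methyl-2-oxo-6-(prop-1-en-2-yl)cyclohexyl]propanoate (both C3 epimers), via lithium enolate 11 (not isolated)
Conditions: MeLi, THF, 0 °C; then 10, −78 °C; AcOH, −78 °C
Reagents that add atoms: none
Why: MeLi cleaves the O–Si bond to the regiodefined lithium enolate, whose Michael addition to methyl acrylate occurs anti to the neighbouring isopropenyl group and so sets the quaternary C10 (S).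

Step 5
Reactants: 12 methyl 3-[(1S,6S)-3-[4,4-dimethoxy-2-(2,2-dimethoxyethyl)butyl]-1-methyl-2-oxo-6-(prop-1-en-2-yl)cyclohexyl]propanoate
Product: 14 methyl 3-[(1S,3S,6S)-3-[4,4-dimethoxy-2-(2,2-dimethoxyethyl)butyl]-3-hydroxy-1-methyl-2-oxo-6-(prop-1-en-2-yl)cyclohexyl]propanoate, via potassium enolate 13 (not isolated)
Conditions: KN(SiMe3)2, THF, −78 → −40 °C; 2-(phenylsulfonyl)-3-phenyloxaziridine, −78 °C; AcOH
Reagents that add atoms: 2-(phenylsulfonyl)-3-phenyloxaziridine O=S(=O)(c1ccccc1)N1OC1c1ccccc1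
Why: Davis enolate hydroxylation: C8–H is the only enolisable ketone position and the oxaziridine attacks the potassium enolate on the face opposite the pseudoaxial C10 methyl, giving the C8 carbinol (3S in 14) with OH cis to the ester arm and the C11 chain cis to the methyl.

Step 6
Reactants: 14 methyl 3-[(1S,3S,6S)-3-[4,4-dimethoxy-2-(2,2-dimethoxyethyl)butyl]-3-hydroxy-1-methyl-2-oxo-6-(prop-1-en-2-yl)cyclohexyl]propanoate
Product: 16 (4aS,5S,8aS)-8a-[4,4-dimethoxy-2-(2,2-dimethoxyethyl)butyl]-4a-methyl-5-(prop-1-en-2-yl)hexahydro-2H-chromene-2,8(3H)-dione, via hydroxy ketone 15 (not isolated)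
Conditions: KOt-Bu (20 mol %), toluene, 4 Å molecular sieves, 100 °C
Reagents that add atoms: none
Why: Anionic α-ketol (acyloin) rearrangement, a 1,2-alkyl shift: in the chair with the C11 chain axial this bond is aligned with the C9 carbonyl and migrates suprafacially from C8 to C9, so C11 stays on the methyl face and the former carbonyl oxygen becomes the C9 alkoxide cis to the ester arm (8aS in 16), where δ-lactonisation with loss of MeOH pulls the equilibrium and blocks the reverse shift.

Step 7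
Reactants: 16 (4aS,5S,8aS)-8a-[4,4-dimethoxy-2-(2,2-dimethoxyethyl)butyl]-4a-methyl-5-(prop-1-en-2-yl)hexahydro-2H-chromene-2,8(3H)-dione
Product: 17 N′-[(4aS,5S,8aS)-8a-[4,4-dimethoxy-2-(2,2-dimethoxyethyl)butyl]-4a-methyl-2-oxo-5-(prop-1-en-2-yl)octahydro-8H-chromen-8-ylidene]-2-(trifluoromethyl)benzenesulfonohydrazide
Conditions: 2-(trifluoromethyl)benzenesulfonohydrazide, PPTS (5 mol %), MeOH, 45 °C
Reagents that add atoms: 2-(trifluoromethyl)benzenesulfonohydrazide NNS(=O)(=O)c1ccccc1C(F)(F)F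
Why: Condensation of the only ketone with the sulfonyl hydrazide gives the N-sulfonylhydrazone while the dimethyl acetals are stable in methanol; no stereocentre is formed (C=N geometry is irrelevant).

Step 8
Reactants: 17 N′-[(4aS,5S,8aS)-8a-[4,4-dimethoxy-2-(2,2-dimethoxyethyl)butyl]-4a-methyl-2-oxo-5-(prop-1-en-2-yl)octahydro-8H-chromen-8-ylidene]-2-(trifluoromethyl)benzenesulfonohydrazide
Product: 18 N′-[(4aS,5S,8aS)-4a-methyl-2-oxo-8a-[4-oxo-2-(2-oxoethyl)butyl]-5-(prop-1-en-2-yl)octahydro-8H-chromen-8-ylidene]-2-(trifluoromethyl)benzenesulfonohydrazide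
Conditions: Amberlyst 15, acetone/H2O (10:1), rt
Reagents that add atoms: water O
Why: Mild acid-catalysed acetal hydrolysis frees both aldehydes while the sulfonylhydrazone and the lactone stay intact; no stereocentre is touched.

Step 9
Reactants: 18 N′-[(4aS,5S,8aS)-4a-methyl-2-oxo-8a-[4-oxo-2-(2-oxoethyl)butyl]-5-(prop-1-en-2-yl)octahydro-8H-chromen-8-ylidene]-2-(trifluoromethyl)benzenesulfonohydrazide
Product: 21 14-O-deacetyl-17-norcrotobarin, via diazo dialdehyde 19 (not isolated), via keto aldehyde 20 (not isolated)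
Conditions: Cs2CO3 (2.2 equiv), 1,4-dioxane (0.01 M), 40 °C
Reagents that add atoms: none
Why: Proposed new method: the caesium salt of the sulfonylhydrazone loses sulfinate at 40 °C to give diazoalkane 19, whose carbon adds to one of the two diastereotopic formyl groups through a chair transition state that keeps both the unreacted arm and C10 equatorial on the forming ring C′ (this sets C12); the betaine loses N2 with a 1,2-hydride shift to give ketone 20, and the carbonate then closes the second ring by aldol addition of the C8 enolate to the remaining aldehyde through a cation-bridged arrangement that places the C14 hydroxyl next to the C15 carbonyl and makes C8 quaternary; the closest known reactions are the base-mediated coupling of N-sulfonylhydrazones with aldehydes to give ketones (formyl C–H insertion, Roskamp-type homologation) and aldol closures of bicyclo[2.2.2]octanes.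

Step 10
Reactants: 21 14-O-deacetyl-17-norcrotobarin
Product: 22 17-norcrotobarin
Conditions: Ac2O, pyridine, DMAP (cat.), CH2Cl2, rt
Reagents that add atoms: acetic anhydride CC(=O)OC(C)=O
Why: DMAP-catalysed acylation of the secondary C14 alcohol proceeds with retention; no stereocentre changes.

Step 11
Reactants: 22 17-norcrotobarin
Product: 23 crotobarin
Conditions: (CH2O)n, N-methylanilinium trifluoroacetate, THF, 65 °C
Reagents that add atoms: formaldehyde (from paraformaldehyde) C=O
Why: Mannich-type α-methylenation (Gras conditions): C16 is the only enolisable position because C8 is quaternary, and the bridgehead C12 forbids an endocyclic alkene, so the exo-methylene enone forms; no stereocentre is touched.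

**Compound list**
1 | 4-(bromomethyl)cyclopent-1-ene | BrCC1CC=CC1 | starting material
2 | 3-(bromomethyl)pentanedial | O=CCC(CBr)CC=O | intermediate
3 | 3-(bromomethyl)-1,1,5,5-tetramethoxypentane | COC(OC)CC(CBr)CC(OC)OC | intermediate
4 | 2-methylcyclohex-2-en-1-one | CC1=CCCCC1=O | starting material
5 | lithium 6-methylcyclohexa-1,5-dien-1-olate | [Li]OC1=CCCC=C1C | intermediate
6 | rac-6-[4,4-dimethoxy-2-(2,2-dimethoxyethyl)butyl]-2-methylcyclohex-2-en-1-one | CC1=CCCC(CC(CC(OC)OC)CC(OC)OC)C1=O | intermediate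
7 | isopropenylmagnesium bromide | CC(=C)[Mg]Br | starting material
8 | bromomagnesium (3S)-6-[4,4-dimethoxy-2-(2,2-dimethoxyethyl)butyl]-2-methyl-3-(prop-1-en-2-yl)cyclohex-1-en-1-olate (both C6 epimers) | Br[Mg]OC1=C(C)[C@H](C(=C)C)CCC1CC(CC(OC)OC)CC(OC)OC | intermediate
9 | trimethyl({(3S)-6-[4,4-dimethoxy-2-(2,2-dimethoxyethyl)butyl]-2-methyl-3-(prop-1-en-2-yl)cyclohex-1-en-1-yl}oxy)silane (both C6 epimers) | C[Si](C)(C)OC1=C(C)[C@H](C(=C)C)CCC1CC(CC(OC)OC)CC(OC)OC | intermediate
10 | methyl acrylate | C=CC(=O)OC | starting material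
11 | lithium (3S)-6-[4,4-dimethoxy-2-(2,2-dimethoxyethyl)butyl]-2-methyl-3-(prop-1-en-2-yl)cyclohex-1-en-1-olate (both C6 epimers) | [Li]OC1=C(C)[C@H](C(=C)C)CCC1CC(CC(OC)OC)CC(OC)OC | intermediate
12 | methyl 3-[(1S,6S)-3-[4,4-dimethoxy-2-(2,2-dimethoxyethyl)butyl]-1-methyl-2-oxo-6-(prop-1-en-2-yl)cyclohexyl]propanoate (both C3 epimers) | O=C1C(CC(CC(OC)OC)CC(OC)OC)CC[C@@H](C(=C)C)[C@]1(C)CCC(=O)OC | intermediate
13 | potassium (5S,6S)-2-[4,4-dimethoxy-2-(2,2-dimethoxyethyl)butyl]-6-(3-methoxy-3-oxopropyl)-6-methyl-5-(prop-1-en-2-yl)cyclohex-1-en-1-olate | [K]OC1=C(CC(CC(OC)OC)CC(OC)OC)CC[C@@H](C(=C)C)[C@]1(C)CCC(=O)OC | intermediate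
14 | methyl 3-[(1S,3S,6S)-3-[4,4-dimethoxy-2-(2,2-dimethoxyethyl)butyl]-3-hydroxy-1-methyl-2-oxo-6-(prop-1-en-2-yl)cyclohexyl]propanoate | O=C1[C@@](O)(CC(CC(OC)OC)CC(OC)OC)CC[C@@H](C(=C)C)[C@]1(C)CCC(=O)OC | intermediate
15 | methyl 3-[(1S,2S,6S)-2-[4,4-dimethoxy-2-(2,2-dimethoxyethyl)butyl]-2-hydroxy-1-methyl-3-oxo-6-(prop-1-en-2-yl)cyclohexyl]propanoate (present as its potassium alkoxide) | O=C1CC[C@@H](C(=C)C)[C@](C)(CCC(=O)OC)[C@@]1(O)CC(CC(OC)OC)CC(OC)OC | intermediate
16 | (4aS,5S,8aS)-8a-[4,4-dimethoxy-2-(2,2-dimethoxyethyl)butyl]-4a-methyl-5-(prop-1-en-2-yl)hexahydro-2H-chromene-2,8(3H)-dione (C8 ketone, cis-fused C3–O–C9 δ-lactone) | O=C1CC[C@@H](C(=C)C)[C@]2(C)CCC(=O)O[C@]12CC(CC(OC)OC)CC(OC)OC | intermediate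
17 | N′-[(4aS,5S,8aS)-8a-[4,4-dimethoxy-2-(2,2-dimethoxyethyl)butyl]-4a-methyl-2-oxo-5-(prop-1-en-2-yl)octahydro-8H-chromen-8-ylidene]-2-(trifluoromethyl)benzenesulfonohydrazide | FC(F)(F)c1ccccc1S(=O)(=O)NN=C1CC[C@@H](C(=C)C)[C@]2(C)CCC(=O)O[C@]12CC(CC(OC)OC)CC(OC)OC | intermediate
18 | N′-[(4aS,5S,8aS)-4a-methyl-2-oxo-8a-[4-oxo-2-(2-oxoethyl)butyl]-5-(prop-1-en-2-yl)octahydro-8H-chromen-8-ylidene]-2-(trifluoromethyl)benzenesulfonohydrazide | FC(F)(F)c1ccccc1S(=O)(=O)NN=C1CC[C@@H](C(=C)C)[C@]2(C)CCC(=O)O[C@]12CC(CC=O)CC=O | intermediate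
19 | (4aS,5S,8aS)-8-diazo-4a-methyl-8a-[4-oxo-2-(2-oxoethyl)butyl]-5-(prop-1-en-2-yl)octahydro-2H-chromen-2-one | [N-]=[N+]=C1CC[C@@H](C(=C)C)[C@]2(C)CCC(=O)O[C@]12CC(CC=O)CC=O | intermediate
20 | tricyclic keto aldehyde: lactone 16 skeleton with ring C′ closed by a C8–C15(=O) bond, C8–H epimerisable, C12 bearing the CH2CHO arm (C13–C14) cis to C10 | C1C(=O)C2CC[C@@H](C(=C)C)[C@]3(C)CCC(=O)O[C@@]32C[C@H]1CC=O | intermediate
21 | 14-O-deacetyl-17-norcrotobarin (14-hydroxy-15-ketone; 5S,8S,9S,10S,12R,14S as in crotobarin) | C1C(=O)[C@]23CC[C@@H](C(=C)C)[C@]4(C)CCC(=O)O[C@@]42C[C@H]1C[C@@H]3O | intermediate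
22 | 17-norcrotobarin (14-acetate, C16 still CH2; 5S,8S,9S,10S,12R,14S) | C1C(=O)[C@]23CC[C@@H](C(=C)C)[C@]4(C)CCC(=O)O[C@@]42C[C@H]1C[C@@H]3OC(C)=O | intermediate
23 | crotobarin (5S,8S,9S,10S,12R,14S) | C=C1C(=O)[C@]23CC[C@@H](C(=C)C)[C@]4(C)CCC(=O)O[C@@]42C[C@H]1C[C@@H]3OC(C)=O | target

**Step count and risks**
Total step count: 11. Longest linear sequence: 11 steps (1 → 23; 10 steps from 4).

Three steps most likely to fail:

Step 3. The asymmetric isopropenyl addition is run on an already alkylated, racemic 2,6-disubstituted enone, so catalyst control over the existing C8 centre and reactivity are untested. Fallback, a change of order: it sets out from 4. The same Cu/diphosphine addition of 7 with Me3SiCl trapping is run on the parent enone to give silyl enol ether F1, and MeLi then 10 give keto ester F2. Only then is C8 alkylated (LiN(i-Pr)2, 3, DMPU, −78 → −30 °C, kept cold to outrun Claisen closure onto the ester). It comes back to the route at 12.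

Step 6. The α-ketol shift of a primary alkyl group is slow and needs the C11 chain axial beside the axial methyl. Ring contraction by C7 migration, or base-induced side reactions of the product ketone, can compete. Fallback, C9–C11 bond by carbonyl addition instead of a shift: it sets out from 4 and passes through F1 and F2 as above. F2 is hydroxylated at C8 (KN(SiMe3)2, Davis oxaziridine) to hydroxy ketone F3. Bromide 3 is turned into Grignard reagent F4 (Mg, THF; then CeCl3), 2.5 equiv of which add to the C9 carbonyl of F3. The C9 alkoxide closes the lactone to hydroxy lactone F5 (the cis-lactone is separated from any C9 epimer). Dess–Martin oxidation of the C8 carbinol comes back to the route at 16.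

Step 9 (the proposed new cascade). The hydrazone anion, or the enolate of 20, can expel the C9 carboxylate by 1,4- or β-elimination. The diazoalkane can also give the C7=C8 alkene or an epoxide, and the arm selection may be modest. Fallback with known reactions: it sets out from 16, which is converted into enol triflate F6 (KN(SiMe3)2, PhNTf2, −78 °C). The acetals are cleaved (Amberlyst 15, wet acetone) to dialdehyde F7. A Nozaki–Hiyama–Kishi closure (CrCl2, NiCl2 cat., DMF) joins C8 to one formyl group to give allylic alcohol F8, and Dess–Martin periodinane gives enone F9. [(Ph3P)CuH]6 in toluene at −40 °C (reductive aldol) then reduces the C7=C8 bond to the C8 copper enolate, which adds to the C14 aldehyde. It comes back to the route at 21.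

**Further compounds**
F1 | step 3 | (S)-trimethyl{[2-methyl-3-(prop-1-en-2-yl)cyclohex-1-en-1-yl]oxy}silane | C[Si](C)(C)OC1=C(C)[C@H](C(=C)C)CCC1
F2 | step 3 | methyl 3-[(1S,6S)-1-methyl-2-oxo-6-(prop-1-en-2-yl)cyclohexyl]propanoate | O=C1CCC[C@@H](C(=C)C)[C@]1(C)CCC(=O)OC
F3 | step 6 | methyl 3-[(1S,6S)-3-hydroxy-1-methyl-2-oxo-6-(prop-1-en-2-yl)cyclohexyl]propanoate (both C3 epimers) | O=C1C(O)CC[C@@H](C(=C)C)[C@]1(C)CCC(=O)OC
F4 | step 6 | [4,4-dimethoxy-2-(2,2-dimethoxyethyl)butyl]magnesium bromide | COC(OC)CC(C[Mg]Br)CC(OC)OC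
F5 | step 6 | (4aS,5S,8aS)-8a-[4,4-dimethoxy-2-(2,2-dimethoxyethyl)butyl]-8-hydroxy-4a-methyl-5-(prop-1-en-2-yl)octahydro-2H-chromen-2-one (C8 epimers) | OC1CC[C@@H](C(=C)C)[C@]2(C)CCC(=O)O[C@]12CC(CC(OC)OC)CC(OC)OC
F6 | step 9 | C8 enol triflate of 16 (C7=C8 alkene, bis-acetal arm) | FC(F)(F)S(=O)(=O)OC1=CC[C@@H](C(=C)C)[C@]2(C)CCC(=O)O[C@]12CC(CC(OC)OC)CC(OC)OC
F7 | step 9 | C8 enol triflate with the 4-oxo-2-(2-oxoethyl)butyl arm | FC(F)(F)S(=O)(=O)OC1=CC[C@@H](C(=C)C)[C@]2(C)CCC(=O)O[C@]12CC(CC=O)CC=O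
F8 | step 9 | tricyclic allylic alcohol: ring C′ closed by C8–C15, C15 carbinol (epimers), C7=C8 alkene, CH2CHO arm on C12 | C1C(O)C2=CC[C@@H](C(=C)C)[C@]3(C)CCC(=O)O[C@@]32C[C@H]1CC=O
F9 | step 9 | tricyclic enone: C15 ketone conjugated with C7=C8, CH2CHO arm on C12 | C1C(=O)C2=CC[C@@H](C(=C)C)[C@]3(C)CCC(=O)O[C@@]32C[C@H]1CC=O
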